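**Retrosynthetic overview**

1. Feature: in the target the ketone carbon on C6 (chromene numbering), its benzylic CH2, C6, C5 and the free oxygen on C5 are five of the six ring atoms of a 3-aryl-4-hydroxypyran-2-one (coumarin) ring; only the lactone carbonyl carbon is missing.
2. Target 18 ⇐ pyranocoumarin 15, by alkaline opening of the lactone and loss of that extra carbon as CO2.
3. 15 ⇐ aryl ester/methyl ester 14, by intramolecular Claisen condensation (pyranone ring, closed last); 14 ⇐ phenol 10 + arylacetic acid 13.
4. 10 ⇐ 5-O-prenyl ether 8, by para-Claisen–Cope relay to C8; 8 ⇐ chromene diol 5, by 7-O-methylation and then 5-O-prenylation.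
5. 5 ⇐ symmetric propargyl ether 3 of methyl 2,4,6-trihydroxybenzoate 1 (pyran ring, closed first on the given benzene ring).

Key step: step 8

Remark: the side-chain phenol is carried as its tert-butyldimethylsilyl ether, which the final alkaline step is expected to remove together with the lactone carbon. The target has no stereocentre; the stereocentres of the transient compounds 9 and 17 are racemic and are lost again.

**Route**

Step 1
Reactants: 1 methyl 2,4,6-trihydroxybenzoate; 2 3-chloro-3-methylbut-1-yne
Product: 3 methyl 2,6-dihydroxy-4-[(2-methylbut-3-yn-2-yl)oxy]benzoate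
Conditions: DBU (1.1 equiv), CuCl2·2H2O (cat.), MeCN, 0 °C
Reagents that add atoms: none
Why: The 4-hydroxyl is the only phenol of 1 not hydrogen-bonded to the ester and is the most acidic, so the copper-catalysed O-propargylation (a Williamson-type etherification through the copper acetylide) with one equivalent of base should stop at the symmetric mono-ether.

Step 2
Reactants: 3 methyl 2,6-dihydroxy-4-[(2-methylbut-3-yn-2-yl)oxy]benzoate
Product: 5 methyl 5,7-dihydroxy-2,2-dimethyl-2H-chromene-6-carboxylate, via allenylphenol 4 (not isolated)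
Conditions: o-xylene, 140 °C, argon
Reagents that add atoms: none
Why: Aryl 1,1-dimethylpropargyl ethers undergo propargyl Claisen rearrangement, 1,5-hydrogen shift and oxa-6π electrocyclisation on heating, and because the two ortho carbons of 3 are equivalent and the ring closes through the unchelated oxygen that carried the propargyl group, only one 2,2-dimethylchromene should form.

Step 3
Reactants: 5 methyl 5,7-dihydroxy-2,2-dimethyl-2H-chromene-6-carboxylate
Product: 6 methyl 5-hydroxy-7-methoxy-2,2-dimethyl-2H-chromene-6-carboxylate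
Conditions: MeI (1.05 equiv), K2CO3 (1.1 equiv), acetone, 0 °C to rt
Reagents that add atoms: iodomethane CI
Why: Williamson methylation with one equivalent of MeI should take the 7-hydroxyl, which has a free ortho position (C8–H), in preference to the 5-hydroxyl, which is wedged between the ester and the peri C4–H of the pyran ring and holds the stronger hydrogen bond to the ester carbonyl.

Step 4
Reactants: 6 methyl 5-hydroxy-7-methoxy-2,2-dimethyl-2H-chromene-6-carboxylate; 7 prenyl bromide (1-bromo-3-methylbut-2-ene)
Product: 8 methyl 7-methoxy-2,2-dimethyl-5-[(3-methylbut-2-en-1-yl)oxy]-2H-chromene-6-carboxylate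
Conditions: K2CO3, DMF, 50 °C
Reagents that add atoms: none
Why: With only the chelated 5-hydroxyl left, Williamson O-alkylation by the reactive allylic bromide in a dipolar aprotic solvent should give the prenyl ether, both ortho carbons being blocked against C-alkylation.

Step 5
Reactants: 8 methyl 7-methoxy-2,2-dimethyl-5-[(3-methylbut-2-en-1-yl)oxy]-2H-chromene-6-carboxylate
Product: 10 methyl 5-hydroxy-7-methoxy-2,2-dimethyl-8-(3-methylbut-2-en-1-yl)-2H-chromene-6-carboxylate, via ortho-dienone 9 (not isolated)
Conditions: PhNEt2, 200 °C, sealed tube, argon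
Reagents that add atoms: none
Why: In this para-Claisen–Cope rearrangement the first [3,3] shift delivers the inverted allyl unit to a blocked ortho carbon (drawn for C6 in 9), the dienone cannot enolise and passes the group on by a Cope [3,3] shift to C8, the only unsubstituted ring carbon and para to the oxygen on C5, where tautomerisation restores the phenol and the double inversion leaves a normal prenyl group.

Step 6
Reactants: 11 4-hydroxyphenylacetic acid
Product: 13 2-[4-(tert-butyldimethylsilyloxy)phenyl]acetic acid, via bis-silyl compound 12 (not isolated)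
Conditions: TBSCl (2.3 equiv), imidazole (4.5 equiv), DMF, rt; then THF/AcOH/H2O, rt
Reagents that add atoms: tert-butyldimethylsilyl chloride CC(C)(C)[Si](C)(C)Cl
Why: Silylation of both acidic hydroxyls followed by selective hydrolysis of the far more labile silyl ester is the standard silyl ether protection of a phenolic acid.

Step 7
Reactants: 10 methyl 5-hydroxy-7-methoxy-2,2-dimethyl-8-(3-methylbut-2-en-1-yl)-2H-chromene-6-carboxylate; 13 2-[4-(tert-butyldimethylsilyloxy)phenyl]acetic acid
Product: 14 methyl 5-({2-[4-(tert-butyldimethylsilyloxy)phenyl]acetyl}oxy)-7-methoxy-2,2-dimethyl-8-(3-methylbut-2-en-1-yl)-2H-chromene-6-carboxylate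
Conditions: DCC (1.3 equiv), DMAP (0.3 equiv), CH2Cl2, 0 °C to rt
Reagents that add atoms: none
Why: Steglich esterification acylates hindered, hydrogen-bonded phenols through the acylpyridinium (or the arylketene derived from it) under neutral conditions that leave the silyl ether, the chromene and the prenyl group untouched.

Step 8
Reactants: 14 methyl 5-({2-[4-(tert-butyldimethylsilyloxy)phenyl]acetyl}oxy)-7-methoxy-2,2-dimethyl-8-(3-methylbut-2-en-1-yl)-2H-chromene-6-carboxylate
Product: 15 3-[4-(tert-butyldimethylsilyloxy)phenyl]-4-hydroxy-5-methoxy-8,8-dimethyl-6-(3-methylbut-2-en-1-yl)pyrano[2,3-h]chromen-2-one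
Conditions: LiN(SiMe3)2 (2.5 equiv), THF (dilute), −78 °C to rt; then cold 1 M HCl
Reagents that add atoms: none
Why: LiN(SiMe3)2 removes a benzylic proton next to the aryl ester carbonyl of 14, the lithium enolate adds to the neighbouring C6 methyl ester, methoxide is lost, and the 3-arylchromane-2,4-dione so formed is deprotonated at once to the lithium 4-oxidocoumarin. The closest known reaction is the base-induced intramolecular Claisen (Dieckmann-type) cyclisation of methyl 2-(arylacetoxy)benzoates to 3-aryl-4-hydroxycoumarins, a relative of the Baker–Venkataraman acyl transfer. The pyranone ring closes in the favoured 6-(enolendo)-exo-trig mode, since both enolate carbons lie in the new ring and the ester C=O is exocyclic to it. No stereocentre is formed. The step needs C-acylation of the di-ortho-substituted ester to win over E1cB loss of the phenoxide (arylketene formation) and over intermolecular condensation. The tether makes the attack intramolecular, the twist of the crowded ester turns its π* face toward the neighbouring acyloxy group, ketene and phenoxide can recombine to the same enolate, and deprotonation of the acidic product is an irreversible sink, which is why an excess of a hindered, weakly nucleophilic amide base at low temperature and high dilution is chosen.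

Step 9
Reactants: 15 3-[4-(tert-butyldimethylsilyloxy)phenyl]-4-hydroxy-5-methoxy-8,8-dimethyl-6-(3-methylbut-2-en-1-yl)pyrano[2,3-h]chromen-2-one
Product: 18 1-[5-hydroxy-7-methoxy-2,2-dimethyl-8-(3-methylbut-2-en-1-yl)-2H-chromen-6-yl]-2-(4-hydroxyphenyl)ethan-1-one, via desilylated coumarin 16 (not isolated), via keto acid 17 (not isolated)
Conditions: NaOH (10% aq.), EtOH, reflux, argon; then 1 M HCl, 0 °C, to pH 4
Reagents that add atoms: none
Why: Hydroxide cleaves the aryl silyl ether and opens the lactone at C2, and the β-keto carboxylate loses CO2 on prolonged heating in the alkaline medium, the classical alkaline degradation of 3-aryl-4-hydroxycoumarins to 2-hydroxydeoxybenzoins, while the chromene, the prenyl group and the methyl ether are inert to base.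

**Compound list**

1 | methyl 2,4,6-trihydroxybenzoate | COC(=O)c1c(O)cc(O)cc1O | starting material
2 | 3-chloro-3-methylbut-1-yne | CC(C)(Cl)C#C | starting material
3 | methyl 2,6-dihydroxy-4-[(2-methylbut-3-yn-2-yl)oxy]benzoate | COC(=O)c1c(O)cc(OC(C)(C)C#C)cc1O | intermediate
4 | methyl 2,4,6-trihydroxy-3-(3-methylbuta-1,2-dien-1-yl)benzoate | COC(=O)c1c(O)cc(O)c(C=C=C(C)C)c1O | intermediate
5 | methyl 5,7-dihydroxy-2,2-dimethyl-2H-chromene-6-carboxylate | COC(=O)c1c(O)cc2OC(C)(C)C=Cc2c1O | intermediate
6 | methyl 5-hydroxy-7-methoxy-2,2-dimethyl-2H-chromene-6-carboxylate | COC(=O)c1c(OC)cc2OC(C)(C)C=Cc2c1O | intermediate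
7 | prenyl bromide (1-bromo-3-methylbut-2-ene) | CC(C)=CCBr | starting material
8 | methyl 7-methoxy-2,2-dimethyl-5-[(3-methylbut-2-en-1-yl)oxy]-2H-chromene-6-carboxylate | COC(=O)c1c(OC)cc2OC(C)(C)C=Cc2c1OCC=C(C)C | intermediate
9 | methyl 7-methoxy-2,2-dimethyl-6-(2-methylbut-3-en-2-yl)-5-oxo-5,6-dihydro-2H-chromene-6-carboxylate (racemic) | COC(=O)C1(C(C)(C)C=C)C(OC)=CC2=C(C=CC(C)(C)O2)C1=O | intermediate
10 | methyl 5-hydroxy-7-methoxy-2,2-dimethyl-8-(3-methylbut-2-en-1-yl)-2H-chromene-6-carboxylate | COC(=O)c1c(OC)c(CC=C(C)C)c2OC(C)(C)C=Cc2c1O | intermediate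
11 | 4-hydroxyphenylacetic acid | OC(=O)Cc1ccc(O)cc1 | starting material
12 | tert-butyldimethylsilyl 2-[4-(tert-butyldimethylsilyloxy)phenyl]acetate | CC(C)(C)[Si](C)(C)OC(=O)Cc1ccc(O[Si](C)(C)C(C)(C)C)cc1 | intermediate
13 | 2-[4-(tert-butyldimethylsilyloxy)phenyl]acetic acid | OC(=O)Cc1ccc(O[Si](C)(C)C(C)(C)C)cc1 | intermediate
14 | methyl 5-({2-[4-(tert-butyldimethylsilyloxy)phenyl]acetyl}oxy)-7-methoxy-2,2-dimethyl-8-(3-methylbut-2-en-1-yl)-2H-chromene-6-carboxylate | COC(=O)c1c(OC)c(CC=C(C)C)c2OC(C)(C)C=Cc2c1OC(=O)Cc1ccc(O[Si](C)(C)C(C)(C)C)cc1 | intermediate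
15 | 3-[4-(tert-butyldimethylsilyloxy)phenyl]-4-hydroxy-5-methoxy-8,8-dimethyl-6-(3-methylbut-2-en-1-yl)pyrano[2,3-h]chromen-2-one | COc1c(CC=C(C)C)c2OC(C)(C)C=Cc2c2oc(=O)c(-c3ccc(O[Si](C)(C)C(C)(C)C)cc3)c(O)c12 | intermediate
16 | 4-hydroxy-3-(4-hydroxyphenyl)-5-methoxy-8,8-dimethyl-6-(3-methylbut-2-en-1-yl)pyrano[2,3-h]chromen-2-one | COc1c(CC=C(C)C)c2OC(C)(C)C=Cc2c2oc(=O)c(-c3ccc(O)cc3)c(O)c12 | intermediate
17 | 3-[5-hydroxy-7-methoxy-2,2-dimethyl-8-(3-methylbut-2-en-1-yl)-2H-chromen-6-yl]-2-(4-hydroxyphenyl)-3-oxopropanoic acid (racemic) | COc1c(CC=C(C)C)c2OC(C)(C)C=Cc2c(O)c1C(=O)C(C(=O)O)c1ccc(O)cc1 | intermediate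
18 | 1-[5-hydroxy-7-methoxy-2,2-dimethyl-8-(3-methylbut-2-en-1-yl)-2H-chromen-6-yl]-2-(4-hydroxyphenyl)ethan-1-one | COc1c(CC=C(C)C)c2c(c(O)c1C(=O)Cc1ccc(O)cc1)C=CC(C)(C)O2 | target

**Step count**

Total: 9 steps. Longest linear sequence: 8 steps (steps 1 to 5 and 7 to 9, from compound 1); step 6 is a one-step side branch.

**Steps most likely to fail**

Step 8. The ester enolate may fragment by E1cB into arylketene and the phenoxide of 10, and the ketene may be captured by the amide base or dimerise before the carbon–carbon bond forms; the crowded methyl ester may also simply react too slowly. The fallback sets out from 10 and comes back at 15 by the thermal phenol–arylmalonate condensation, which is known for 3-aryl-4-hydroxycoumarins. Saponification of 10 (KOH, aqueous ethylene glycol, 120 °C) would give 5-hydroxy-7-methoxy-2,2-dimethyl-8-(3-methylbut-2-en-1-yl)-2H-chromene-6-carboxylic acid F1. This electron-rich salicylic acid should lose CO2 on acidification and brief warming to give 7-methoxy-2,2-dimethyl-8-(3-methylbut-2-en-1-yl)-2H-chromen-5-ol F2. Copper-catalysed α-arylation of diethyl malonate with commercial tert-butyl(4-iodophenoxy)dimethylsilane (CuI, 2-picolinic acid, Cs2CO3, dioxane, rt) would give diethyl 2-[4-(tert-butyldimethylsilyloxy)phenyl]malonate F3. Heating F2 with F3 in diphenyl ether at about 250 °C with removal of ethanol should acylate the oxygen on C5 and then C6, the only unsubstituted ring carbon, and give 15.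

Step 3. Discrimination between the two phenoxides may be poor, so that the 5-methyl ether and the dimethyl ether form alongside 6. The fallback sets out from 5 and comes back at 6 and replaces kinetic discrimination by chelation-controlled ether cleavage. Exhaustive methylation (excess MeI, K2CO3, DMF) would give methyl 5,7-dimethoxy-2,2-dimethyl-2H-chromene-6-carboxylate F4. BCl3 (1.1 equiv, CH2Cl2, −78 °C) is then expected to cleave the more crowded methoxyl on C5, which is twisted out of the ring plane between the ester and the pyran ring and is held to the ester carbonyl through boron, leaving the 7-methoxyl and giving 6.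

Step 5. The prenyl ether may lose isoprene on heating (returning 6), or the relay from the ortho dienone may be incomplete and give abnormal shift products. The fallback sets out from 6 and comes back at 10 by halogenation and cross-coupling. N-Iodosuccinimide (MeCN, 0 °C) should iodinate C8, the only free ring position and para to the 5-hydroxyl, to give methyl 5-hydroxy-8-iodo-7-methoxy-2,2-dimethyl-2H-chromene-6-carboxylate F5. Stille coupling of F5 with tributyl(3-methylbut-2-en-1-yl)stannane (Pd(PPh3)4, DMF, 90 °C), under conditions chosen for the linear allyl transfer, should give 10.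

**Further compounds**

F1 | step 8 | 5-hydroxy-7-methoxy-2,2-dimethyl-8-(3-methylbut-2-en-1-yl)-2H-chromene-6-carboxylic acid | OC(=O)c1c(OC)c(CC=C(C)C)c2OC(C)(C)C=Cc2c1O
F2 | step 8 | 7-methoxy-2,2-dimethyl-8-(3-methylbut-2-en-1-yl)-2H-chromen-5-ol | COc1cc(O)c2C=CC(C)(C)Oc2c1CC=C(C)C
F3 | step 8 | diethyl 2-[4-(tert-butyldimethylsilyloxy)phenyl]malonate | CCOC(=O)C(C(=O)OCC)c1ccc(O[Si](C)(C)C(C)(C)C)cc1
F4 | step 3 | methyl 5,7-dimethoxy-2,2-dimethyl-2H-chromene-6-carboxylate | COC(=O)c1c(OC)cc2OC(C)(C)C=Cc2c1OC
F5 | step 5 | methyl 5-hydroxy-8-iodo-7-methoxy-2,2-dimethyl-2H-chromene-6-carboxylate | COC(=O)c1c(OC)c(I)c2OC(C)(C)C=Cc2c1O
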